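# Synthesis proposal for the daucane diester 31 (CNP0305796.2)

Target atoms are numbered as follows and the numbers are used for all intermediates. Seven ring: C1 (acetoxy carbon), C2, C3 (quaternary, methyl), C7 (ring-fusion CH), C8 (aroyloxy carbon), C9, C10 (methyl-bearing alkene carbon). Five ring: C3, C4, C5, C6 (tertiary carbinol with isopropyl), C7.

## The problem

Compound 31 is a cyclopentane trans-fused to a cycloheptene, with five stereocentres: the all-carbon quaternary C3, the tertiary carbinol C6, the ring-fusion C7 and the two allylic ester carbons C8 and C1. C6, C7 and C8 are contiguous, and C7 lies between two fully substituted carbons. On the five ring the C3 methyl, the C7–C8 bond and the C6 hydroxyl share one face; the oxygens at C8 and C1 are both trans to the angular methyl. C3 has no neighbour that could induce it and must come from an enantioselective reaction. Once set, C3 can direct C7 and C6 in a ring closure, the free C6 hydroxyl can steer C8 by chelation, and the axial angular methyl can steer C1. The C6/C8 dioxygenation is an aldol array, so retro-aldol and dehydration threaten whenever C8 is a carbonyl. Two different allylic esters flank C9=C10; they do not tolerate base (cleavage, migration) or strong acid (ionisation), and the phenol and the tertiary alcohol must stay free at the end. The secondary hydroxyls at C1 and C8 carry different acyl groups and therefore have to appear at different times. The enabling feature is that the C6 carbinol is β to C8 through C7: the C6–C7 bond of the five ring is the bond of an aldol between a C8 ester enolate and an isopropyl ketone.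

## Retrosynthesis

**End game (31, 30, 29).** Only heteroatom bonds are cut: the phenol silyl ether of 30 and then the C1 acetate, back to alcohol 29. The aroyl group at C8 is already in place in 29, so the two secondary allylic hydroxyls never compete. The forward steps are a selective acetylation (tertiary C6–OH stays free) and a buffered desilylation.

**Seven ring, C1–C10 (29 from 27).** The ring is opened between the carbinol C1 and the alkene carbon C10, giving the (Z)-iodoalkene aldehyde 27, which comes from acetal 26. A Nozaki–Hiyama–Kishi closure is preferred to metathesis at C9=C10, which would have to form a trisubstituted alkene between two oxygenated allylic carbons, or to a closure at C8–C9, which would leave C8 unset. It forms ring and C1 carbinol together, tolerates the ester and the free tertiary hydroxyl, and takes its alkene geometry from the iodide. The forward reaction must close a seven ring and place the C1 oxygen trans to the angular methyl.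

**C8 ester and iodoalkene (26 from 21 and 24; 21 from 19; 19 from 17 and 18).** The C8–O acyl bond is cut to diol 21 and the silyl-protected acid 24 (from 4-hydroxybenzoic acid 22). The iodoalkene 21 is traced to propargylic alcohol 19, and the C8–C9 bond is cut to β-hydroxy aldehyde 17 and propynylmagnesium bromide 18. Aldehyde 17 comes from ester 15 through diol 16. The forward addition must set C8; the free C6 hydroxyl is kept as the chelating control element.

**Key disconnection, C6–C7 (15 from 13).** Cutting the aldol bond opens the five ring to the acyclic α-bromo ester 13, which carries only the quaternary C3. The halide fixes the site of enolate formation in the presence of the ketone, which no base-mediated aldol could do. The forward step, through samarium enolate 14, must set C6 and C7 relative to C3.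

**Bromo ketone (13 from 12, 10 and 8).** The isopropyl ketone is traced to the trisubstituted alkene of ester 8: bromination of 8 gives 10, hydroboration–oxidation gives alcohol 12, and oxidation gives 13. Keeping the ketone latent until after bromination means the ester is the only enolisable carbonyl when the halogen is introduced. Carrying C1 as a dimethyl acetal rather than a protected alcohol avoids δ-lactonisation onto the C8 ester and a later redox pair, and gives the C2 arm a β-branch.

**The two arms on C3 (8 from 7, 6 and 4).** The two-carbon arms C7–C8 (ester) and C2–C1 (aldehyde level) are read as a cleaved cyclopentanone. Reconnecting C1 to C8 gives ketone 4 through aldehyde ester 7 and α-ketol 6. The forward cleavage must occur on the side of the ketone remote from the quaternary carbon and must spare the alkene, which excludes ozonolysis.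

**Quaternary centre (4 from 1 and 2).** The C3–C4 bond is cut to 3-methylcyclopent-2-en-1-one 2 and the Grignard reagent 3 of 5-bromo-2-methylpent-2-ene 1. The asymmetric conjugate addition must deliver the (R)-ketone.

## Roads not taken

**Alternative 1:** Büchner ring expansion. The cut removes C3–C7 and C3–C2 together and reads the seven ring as an expanded benzene. A dirhodium carboxylate such as Rh2(OAc)4 would turn diazo ketone A2 into a carbene at C3 that adds to the C7–C2 bond of the dimethoxytoluene ring; ring opening gives trienone A1.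
- Merits: both rings and the quaternary centre arise in one catalytic step from a cheap arene that already holds the C10 methyl and the oxygens at C1 and C8. A1 would be reached in far fewer operations than the 16 steps the chosen plan needs to reach bicycle 29.
- Weak points: the carbene carbon bears a methyl, so 1,2-hydride shift competes. C3 is controlled only by C6 across the forming ring. Two ortho bonds compete. In A1 the carbons C7, C8 and C1 are all trigonal, so the trans ring fusion and both carbinols remain to be set on a cross-conjugated system. The C4 ketone has no counterpart in 31 and must be deleted.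
- Comparison: this road is better in skeletal economy. The chosen plan sets against this an identifiable control element for each of C6, C7, C8 and C1 and no deoxygenation.

**Alternative 2:** De Mayo photocycloaddition and retro-aldol. The cut removes C3–C7 and C1–C2. Irradiation of enol acetate A4 joins the enone to the tethered 1,1-disubstituted alkene, and methanolysis with retro-aldol fragmentation in the same pot would give dione A3.
- Merits: two C–C bonds, the quaternary centre and both rings in one operation; the C8 oxygen is present from the start and can bias the face of cycloaddition. It reaches the bicyclic skeleton sooner than the chosen plan.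
- Weak points: in A3 the C7 hydrogen lies between the C6 ketone and the C8 silyloxy group, so the basic fragmentation invites β-elimination. The ring fusion is set by protonation. A3 lacks both the isopropyl group and the C9=C10 alkene: isopropyl addition to an enolisable ketone next to the ring fusion, in the presence of a second ketone, and a regioselective dehydrogenation remain. Photochemistry also limits throughput.
- Comparison: the chosen plan is longer but forms the tertiary carbinol intramolecularly and never places a leaving group β to a ketone with an acidic C7 hydrogen.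

**Alternative 3:** Conjugate methylation with aldol trapping. The cuts are C3–CH3 and C7–C8, with no ring formed. Copper-catalysed addition of Al(CH3)3 to enone A6 and in situ aldol trapping with iodoenal A7 would give cyclopentanone A5.
- Merits: this is the most convergent road. The five ring is bought, three components are joined in one step, the iodoalkene arrives complete, and a route of roughly eleven steps is conceivable against 18 here. In step economy it is clearly better.
- Weak points: the choice between the methyl and the silyloxyethyl arm at C3 that decides C7 is the same as in the chosen plan, but without a chelate to organise it. The C8 carbinol depends on an aldol of modest intrinsic selectivity. The isopropyl group must then be added to a hindered, enolisable β-hydroxy cyclopentanone, where retro-aldol, enolisation and reduction compete.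
- Comparison: the chosen plan spends about seven more steps. It sets against this a tertiary carbinol formed under non-basic, chelated conditions together with C7, and a C8 centre set by the free C6 hydroxyl.

Key step: step 8

## Route

Assumption: centres that are destroyed later (the carbinol carbon of 6, the C–Br carbon of 10–13, the carbinol carbon of 12) are carried as epimer mixtures.

Step 1
Reactants: 1 5-bromo-2-methylpent-2-ene; 2 3-methylcyclopent-2-en-1-one
Product: 4 (3R)-3-methyl-3-(4-methylpent-3-en-1-yl)cyclopentan-1-one, via Grignard reagent 3 (not isolated)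
Conditions: Mg, Et2O, reflux; then 2, Cu(OTf)2 (cat.), chiral imidazolinium NHC precursor (cat.), Et2O, −30 to 0 °C; aq NH4Cl
Reagents that add atoms: none
Why: Copper/NHC-catalysed asymmetric conjugate addition of a Grignard reagent to a β-substituted cyclic enone builds the quaternary C3; the ligand enantiomer is chosen to give the (R)-ketone and the magnesium enolate is simply protonated.

Step 2
Reactants: 4 (3R)-3-methyl-3-(4-methylpent-3-en-1-yl)cyclopentan-1-one
Product: 6 (4R)-2-hydroxy-4-methyl-4-(4-methylpent-3-en-1-yl)cyclopentan-1-one (C2 epimers), via potassium enolate 5 (not isolated)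
Conditions: KN(SiMe3)2, THF, −78 °C; then 2-(phenylsulfonyl)-3-phenyloxaziridine, −78 °C; aq NH4Cl
Reagents that add atoms: 2-(phenylsulfonyl)-3-phenyloxaziridine, O=S(=O)(c1ccccc1)N1OC1c1ccccc1
Why: Kinetic deprotonation takes the methylene remote from the quaternary carbon (the other is neopentylic) and the enolate is oxidised by the N-sulfonyloxaziridine (Davis oxidation) without touching the alkene. The new carbinol centre is destroyed in step 3; a cold quench avoids α-ketol transposition, which would exchange the two arms on C3.

Step 3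
Reactants: 6 (4R)-2-hydroxy-4-methyl-4-(4-methylpent-3-en-1-yl)cyclopentan-1-one
Product: 7 methyl (3R)-3,7-dimethyl-3-(2-oxoethyl)oct-6-enoate
Conditions: Pb(OAc)4, MeOH/toluene, 0 °C to rt
Reagents that add atoms: methanol, CO
Why: Pb(OAc)4 cleaves the α-ketol through its methyl hemiketal (Criegee-type glycol cleavage), so the carbonyl carbon leaves as the C8 methyl ester and the carbinol carbon as the C1 aldehyde. The two arms on C3 are differentiated in one step and the alkene survives.

Step 4
Reactants: 7 methyl (3R)-3,7-dimethyl-3-(2-oxoethyl)oct-6-enoate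
Product: 8 methyl (3R)-3-(2,2-dimethoxyethyl)-3,7-dimethyloct-6-enoate
Conditions: HC(OMe)3, MeOH, pyridinium p-toluenesulfonate (cat.), rt
Reagents that add atoms: trimethyl orthoformate, COC(OC)OC; methanol, CO
Why: Acid-catalysed acetalisation with the orthoformate as water scavenger masks C1 at the aldehyde level; an acetal cannot lactonise onto the C8 ester as a C1 alcohol would.

Step 5
Reactants: 8 methyl (3R)-3-(2,2-dimethoxyethyl)-3,7-dimethyloct-6-enoate
Product: 10 methyl (3R)-2-bromo-3-(2,2-dimethoxyethyl)-3,7-dimethyloct-6-enoate (C2 epimers), via silyl ketene acetal 9 (not isolated)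
Conditions: LiN(iPr)2, THF, −78 °C; Me3SiCl; then N-bromosuccinimide, −78 to 0 °C
Reagents that add atoms: N-bromosuccinimide, O=C1CCC(=O)N1Br
Why: The ester is the only enolisable carbonyl at this stage, so its enolate is trapped as the silyl ketene acetal and brominated (α-halogenation of an ester enolate equivalent). The isolated alkene does not react at low temperature and both bromide epimers converge in step 8.

Step 6
Reactants: 10 methyl (3R)-2-bromo-3-(2,2-dimethoxyethyl)-3,7-dimethyloct-6-enoate
Product: 12 methyl (3R)-2-bromo-3-(2,2-dimethoxyethyl)-6-hydroxy-3,7-dimethyloctanoate (C2/C6 epimer mixture), via alkylborane 11 (not isolated)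
Conditions: BH3·THF, THF, 0 °C; then 30% H2O2, aq NaHCO3, 0 °C to rt
Reagents that add atoms: hydrogen peroxide, OO
Why: Hydroboration of the trisubstituted alkene places boron on the less substituted carbon C6 (anti-Markovnikov) much faster than borane attacks an ester or acetal. Bicarbonate-buffered peroxide oxidation spares the hindered neopentylic bromo ester.

Step 7
Reactants: 12 methyl (3R)-2-bromo-3-(2,2-dimethoxyethyl)-6-hydroxy-3,7-dimethyloctanoate
Product: 13 methyl (3R)-2-bromo-3-(2,2-dimethoxyethyl)-3,7-dimethyl-6-oxooctanoate (C2 epimers)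
Conditions: Dess–Martin periodinane, NaHCO3, CH2Cl2, rt
Reagents that add atoms: none
Why: Dess–Martin oxidation of the secondary alcohol under buffered, near-neutral conditions gives the isopropyl ketone without loss of bromide.

Step 8
Reactants: 13 methyl (3R)-2-bromo-3-(2,2-dimethoxyethyl)-3,7-dimethyl-6-oxooctanoate
Product: 15 methyl (1R,2R,5R)-2-(2,2-dimethoxyethyl)-5-hydroxy-2-methyl-5-(propan-2-yl)cyclopentane-1-carboxylate, via samarium enolate 14 (not isolated)
Conditions: SmI2 (2.5 equiv), THF, −78 °C; aq NH4Cl
Reagents that add atoms: none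
Why: Two single-electron transfers from SmI2 cleave the C7–Br bond (both epimers converge) and give the trivalent samarium ester enolate 14, which adds to the tethered isopropyl ketone to form C6–C7; the closest known reaction type is the SmI2-promoted intramolecular Reformatsky reaction of α-halo esters with ketones. The five ring closes in 5-(enolexo)-exo-trig mode. C6 is controlled by the metal: samarium bridges the enolate and ketone oxygens in a six-membered chelate, so the new hydroxyl ends cis to the C8 ester. C7 is controlled by C3: in the closing transition state C4 stands perpendicular to the enolate plane, and of the two other C3 substituents the one next to the ester carbon suffers allylic strain with the ligated samarium–oxygen or methoxy group, so the methyl takes that place and the β-branched acetal arm points away, which puts the ester cis to the methyl and trans to the arm as in 31. The selectivity the step needs is this choice of enolate face relative to C3, and it rests on the size difference between methyl and the CH2CH(OMe)2 arm and on the acetal being too remote to chelate the metal. Low temperature and the oxophilic metal hold the tertiary aldolate against retro-aldol. Without a strong donor additive SmI2 reduces the bromide well before the ketone.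

Step 9
Reactants: 15 methyl (1R,2R,5R)-2-(2,2-dimethoxyethyl)-5-hydroxy-2-methyl-5-(propan-2-yl)cyclopentane-1-carboxylate
Product: 16 (1R,2S,3R)-3-(2,2-dimethoxyethyl)-2-(hydroxymethyl)-3-methyl-1-(propan-2-yl)cyclopentan-1-ol
Conditions: LiAlH4, THF, 0 °C
Reagents that add atoms: none
Why: Hydride reduction of the hindered β-hydroxy ester gives the 1,3-diol; the acetal is inert and the three stereocentres are untouched.

Step 10
Reactants: 16 (1R,2S,3R)-3-(2,2-dimethoxyethyl)-2-(hydroxymethyl)-3-methyl-1-(propan-2-yl)cyclopentan-1-ol
Product: 17 (1R,2R,5R)-2-(2,2-dimethoxyethyl)-5-hydroxy-2-methyl-5-(propan-2-yl)cyclopentane-1-carbaldehyde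
Conditions: Dess–Martin periodinane, NaHCO3, CH2Cl2, 0 °C
Reagents that add atoms: none
Why: The periodinane oxidises the primary alcohol and cannot oxidise the tertiary one. Buffering and low temperature limit dehydration, retro-aldol and C7 epimerisation of the β-hydroxy aldehyde, which is used at once.

Step 11
Reactants: 17 (1R,2R,5R)-2-(2,2-dimethoxyethyl)-5-hydroxy-2-methyl-5-(propan-2-yl)cyclopentane-1-carbaldehyde; 18 prop-1-yn-1-ylmagnesium bromide
Product: 19 (1R,2S,3R)-3-(2,2-dimethoxyethyl)-2-[(1R)-1-hydroxybut-2-yn-1-yl]-3-methyl-1-(propan-2-yl)cyclopentan-1-ol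
Conditions: 18 (3 equiv), THF, −78 to −20 °C; aq NH4Cl
Reagents that add atoms: none
Why: The first equivalent forms the C6 magnesium alkoxide, which chelates the aldehyde oxygen in a six-membered ring. The alkynyl group then adds to the face of C8 syn to H7 and anti to the quaternary C3 (Cram-chelate addition), giving the (R)-carbinol that corresponds to C8 of 31 (the descriptor becomes S in the bicycle only through a priority change).

Step 12
Reactants: 19 (1R,2S,3R)-3-(2,2-dimethoxyethyl)-2-[(1R)-1-hydroxybut-2-yn-1-yl]-3-methyl-1-(propan-2-yl)cyclopentan-1-ol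
Product: 21 (1R,2S,3R)-3-(2,2-dimethoxyethyl)-2-[(1R,2Z)-1-hydroxy-3-iodobut-2-en-1-yl]-3-methyl-1-(propan-2-yl)cyclopentan-1-ol, via alkenylaluminate 20 (not isolated)
Conditions: NaAlH2(OCH2CH2OMe)2, THF, 0 °C to rt; EtOAc; then I2, THF, −78 to 0 °C
Reagents that add atoms: iodine, II
Why: The propargylic alkoxide directs trans-hydroalumination (aluminium on the distal carbon C10, hydride on C9) and iodine replaces aluminium with retention. The iodide therefore ends cis to C8, the (Z)-geometry an endocyclic alkene requires.

Step 13
Reactants: 22 4-hydroxybenzoic acid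
Product: 24 4-[(tert-butyldimethylsilyl)oxy]benzoic acid, via bis-silyl compound 23 (not isolated)
Conditions: tert-butyldimethylsilyl chloride (2.2 equiv), imidazole, DMF, rt; then AcOH, THF/H2O, rt
Reagents that add atoms: tert-butyldimethylsilyl chloride, CC(C)(C)[Si](C)(C)Cl
Why: Exhaustive silylation followed by selective hydrolysis of the labile silyl ester leaves the phenol as a silyl ether, removable at the end without touching carboxylic esters.

Step 14
Reactants: 21 (1R,2S,3R)-3-(2,2-dimethoxyethyl)-2-[(1R,2Z)-1-hydroxy-3-iodobut-2-en-1-yl]-3-methyl-1-(propan-2-yl)cyclopentan-1-ol; 24 4-[(tert-butyldimethylsilyl)oxy]benzoic acid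
Product: 26 (1R,2Z)-1-[(1S,2R,5R)-2-(2,2-dimethoxyethyl)-5-hydroxy-2-methyl-5-(propan-2-yl)cyclopentyl]-3-iodobut-2-en-1-yl 4-[(tert-butyldimethylsilyl)oxy]benzoate, via mixed anhydride 25 (not isolated)
Conditions: 24, 2,4,6-trichlorobenzoyl chloride, Et3N, THF, rt; then 21, DMAP, toluene, rt
Reagents that add atoms: none
Why: Yamaguchi esterification acylates the hindered secondary allylic C8 hydroxyl through the acylpyridinium ion, while the tertiary C6 hydroxyl is too hindered to react. Installing the aroyl group now keeps the C8 and C1 oxygens distinguishable.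

Step 15
Reactants: 26 (1R,2Z)-1-[(1S,2R,5R)-2-(2,2-dimethoxyethyl)-5-hydroxy-2-methyl-5-(propan-2-yl)cyclopentyl]-3-iodobut-2-en-1-yl 4-[(tert-butyldimethylsilyl)oxy]benzoate
Product: 27 (1R,2Z)-1-[(1S,2R,5R)-2-hydroxy-5-methyl-5-(2-oxoethyl)-2-(propan-2-yl)cyclopentyl]-3-iodobut-2-en-1-yl 4-[(tert-butyldimethylsilyl)oxy]benzoate
Conditions: pyridinium p-toluenesulfonate (cat.), acetone/H2O, 40 °C
Reagents that add atoms: water, O
Why: Mild acid-catalysed hydrolysis of the dimethyl acetal frees the C1 aldehyde; the aryl silyl ether, the allylic ester and the tertiary alcohol tolerate the weak acid. The C6 hydroxyl is trans to the C2 arm and cannot form a lactol.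

Step 16
Reactants: 27 (1R,2Z)-1-[(1S,2R,5R)-2-hydroxy-5-methyl-5-(2-oxoethyl)-2-(propan-2-yl)cyclopentyl]-3-iodobut-2-en-1-yl 4-[(tert-butyldimethylsilyl)oxy]benzoate
Product: 29 (1R,3aR,5S,8S,8aS)-1,5-dihydroxy-3a,6-dimethyl-1-(propan-2-yl)-1,2,3,3a,4,5,8,8a-octahydroazulen-8-yl 4-[(tert-butyldimethylsilyl)oxy]benzoate, via alkenylchromium species 28 (not isolated)
Conditions: CrCl2 (excess), NiCl2 (cat.), degassed DMSO, rt, high dilution
Reagents that add atoms: none
Why: Nozaki–Hiyama–Kishi reaction: zerovalent nickel inserts into the C10–I bond, transmetalation gives a trivalent chromium alkenyl that adds to the C1 aldehyde and closes the seven ring with retention of alkene geometry. The chromium alkoxide is expected to take the pseudo-equatorial position trans to the axial C3 methyl, avoiding a syn-diaxial contact, which is the (S)-configuration at C1.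

Step 17
Reactants: 29 (1R,3aR,5S,8S,8aS)-1,5-dihydroxy-3a,6-dimethyl-1-(propan-2-yl)-1,2,3,3a,4,5,8,8a-octahydroazulen-8-yl 4-[(tert-butyldimethylsilyl)oxy]benzoate
Product: 30 (1R,3aR,5S,8S,8aS)-5-(acetyloxy)-1-hydroxy-3a,6-dimethyl-1-(propan-2-yl)-1,2,3,3a,4,5,8,8a-octahydroazulen-8-yl 4-[(tert-butyldimethylsilyl)oxy]benzoate
Conditions: Ac2O, pyridine, DMAP (cat.), CH2Cl2, 0 °C to rt
Reagents that add atoms: acetic anhydride, CC(=O)OC(C)=O
Why: DMAP-catalysed acetylation takes the secondary allylic C1 hydroxyl; the tertiary C6 hydroxyl is not acylated under these conditions.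

Step 18
Reactants: 30 (1R,3aR,5S,8S,8aS)-5-(acetyloxy)-1-hydroxy-3a,6-dimethyl-1-(propan-2-yl)-1,2,3,3a,4,5,8,8a-octahydroazulen-8-yl 4-[(tert-butyldimethylsilyl)oxy]benzoate
Product: 31 (1R,3aR,5S,8S,8aS)-5-(acetyloxy)-1-hydroxy-3a,6-dimethyl-1-(propan-2-yl)-1,2,3,3a,4,5,8,8a-octahydroazulen-8-yl 4-hydroxybenzoate
Conditions: Bu4NF, AcOH, THF, 0 °C
Reagents that add atoms: none
Why: Buffered fluoride cleaves the aryl silyl ether selectively; the acetic acid buffer prevents the basic conditions that would cleave or migrate the two esters.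

## Compound list

1 | 5-bromo-2-methylpent-2-ene | CC(C)=CCCBr | starting material
2 | 3-methylcyclopent-2-en-1-one | CC1=CC(=O)CC1 | starting material
3 | (4-methylpent-3-en-1-yl)magnesium bromide | CC(C)=CCC[Mg]Br | intermediate
4 | (3R)-3-methyl-3-(4-methylpent-3-en-1-yl)cyclopentan-1-one | O=C1C[C@](C)(CCC=C(C)C)CC1 | intermediate
5 | potassium (4R)-4-methyl-4-(4-methylpent-3-en-1-yl)cyclopent-1-en-1-olate | [K+].[O-]C1=CC[C@@](C)(CCC=C(C)C)C1 | intermediate
6 | (4R)-2-hydroxy-4-methyl-4-(4-methylpent-3-en-1-yl)cyclopentan-1-one (C2 epimers) | O=C1C[C@](C)(CCC=C(C)C)CC1O | intermediate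
7 | methyl (3R)-3,7-dimethyl-3-(2-oxoethyl)oct-6-enoate | COC(=O)C[C@@](C)(CC=O)CCC=C(C)C | intermediate
8 | methyl (3R)-3-(2,2-dimethoxyethyl)-3,7-dimethyloct-6-enoate | COC(=O)C[C@@](C)(CC(OC)OC)CCC=C(C)C | intermediate
9 | {[(3R)-3-(2,2-dimethoxyethyl)-1-methoxy-3,7-dimethylocta-1,6-dien-1-yl]oxy}(trimethyl)silane (silyl ketene acetal, geometry unassigned) | COC(O[Si](C)(C)C)=C[C@@](C)(CC(OC)OC)CCC=C(C)C | intermediate
10 | methyl (3R)-2-bromo-3-(2,2-dimethoxyethyl)-3,7-dimethyloct-6-enoate (C2 epimers) | COC(=O)C(Br)[C@@](C)(CC(OC)OC)CCC=C(C)C | intermediate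
11 | methyl (3R)-6-boranyl-2-bromo-3-(2,2-dimethoxyethyl)-3,7-dimethyloctanoate (alkylborane, drawn as the monoalkylborane) | COC(=O)C(Br)[C@@](C)(CC(OC)OC)CCC(B)C(C)C | intermediate
12 | methyl (3R)-2-bromo-3-(2,2-dimethoxyethyl)-6-hydroxy-3,7-dimethyloctanoate (C2/C6 epimers) | COC(=O)C(Br)[C@@](C)(CC(OC)OC)CCC(O)C(C)C | intermediate
13 | methyl (3R)-2-bromo-3-(2,2-dimethoxyethyl)-3,7-dimethyl-6-oxooctanoate (C2 epimers) | COC(=O)C(Br)[C@@](C)(CC(OC)OC)CCC(=O)C(C)C | intermediate
14 | diiodosamarium enolate of methyl (3R)-3-(2,2-dimethoxyethyl)-3,7-dimethyl-6-oxooctanoate | COC(O[Sm](I)I)=C[C@@](C)(CC(OC)OC)CCC(=O)C(C)C | intermediate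
15 | methyl (1R,2R,5R)-2-(2,2-dimethoxyethyl)-5-hydroxy-2-methyl-5-(propan-2-yl)cyclopentane-1-carboxylate | COC(=O)[C@H]1[C@](O)(C(C)C)CC[C@]1(C)CC(OC)OC | intermediate
16 | (1R,2S,3R)-3-(2,2-dimethoxyethyl)-2-(hydroxymethyl)-3-methyl-1-(propan-2-yl)cyclopentan-1-ol | OC[C@H]1[C@](O)(C(C)C)CC[C@]1(C)CC(OC)OC | intermediate
17 | (1R,2R,5R)-2-(2,2-dimethoxyethyl)-5-hydroxy-2-methyl-5-(propan-2-yl)cyclopentane-1-carbaldehyde | O=C[C@H]1[C@](O)(C(C)C)CC[C@]1(C)CC(OC)OC | intermediate
18 | prop-1-yn-1-ylmagnesium bromide | CC#C[Mg]Br | starting material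
19 | (1R,2S,3R)-3-(2,2-dimethoxyethyl)-2-[(1R)-1-hydroxybut-2-yn-1-yl]-3-methyl-1-(propan-2-yl)cyclopentan-1-ol | CC#C[C@H](O)[C@H]1[C@](O)(C(C)C)CC[C@]1(C)CC(OC)OC | intermediate
20 | sodium cyclic (Z)-alkenylaluminate of 19 (1,2-oxaluminole ring through O8 and C10; tertiary hydroxyl drawn free) | CC1=C[C@@H]([C@H]2[C@](O)(C(C)C)CC[C@]2(C)CC(OC)OC)O[Al-]1(OCCOC)OCCOC.[Na+] | intermediate
21 | (1R,2S,3R)-3-(2,2-dimethoxyethyl)-2-[(1R,2Z)-1-hydroxy-3-iodobut-2-en-1-yl]-3-methyl-1-(propan-2-yl)cyclopentan-1-ol | C/C(I)=C/[C@H](O)[C@H]1[C@](O)(C(C)C)CC[C@]1(C)CC(OC)OC | intermediate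
22 | 4-hydroxybenzoic acid | OC(=O)c1ccc(O)cc1 | starting material
23 | tert-butyldimethylsilyl 4-[(tert-butyldimethylsilyl)oxy]benzoate | CC(C)(C)[Si](C)(C)OC(=O)c1ccc(O[Si](C)(C)C(C)(C)C)cc1 | intermediate
24 | 4-[(tert-butyldimethylsilyl)oxy]benzoic acid | OC(=O)c1ccc(O[Si](C)(C)C(C)(C)C)cc1 | intermediate
25 | 4-[(tert-butyldimethylsilyl)oxy]benzoic 2,4,6-trichlorobenzoic anhydride | O=C(OC(=O)c1c(Cl)cc(Cl)cc1Cl)c1ccc(O[Si](C)(C)C(C)(C)C)cc1 | intermediate
26 | (1R,2Z)-1-[(1S,2R,5R)-2-(2,2-dimethoxyethyl)-5-hydroxy-2-methyl-5-(propan-2-yl)cyclopentyl]-3-iodobut-2-en-1-yl 4-[(tert-butyldimethylsilyl)oxy]benzoate | C/C(I)=C/[C@H](OC(=O)c1ccc(O[Si](C)(C)C(C)(C)C)cc1)[C@H]1[C@](O)(C(C)C)CC[C@]1(C)CC(OC)OC | intermediate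
27 | (1R,2Z)-1-[(1S,2R,5R)-2-hydroxy-5-methyl-5-(2-oxoethyl)-2-(propan-2-yl)cyclopentyl]-3-iodobut-2-en-1-yl 4-[(tert-butyldimethylsilyl)oxy]benzoate | C/C(I)=C/[C@H](OC(=O)c1ccc(O[Si](C)(C)C(C)(C)C)cc1)[C@H]1[C@](O)(C(C)C)CC[C@]1(C)CC=O | intermediate
28 | dichlorochromium alkenyl derived from 27 (chromium in place of iodine at C10) | C/C([Cr](Cl)Cl)=C/[C@H](OC(=O)c1ccc(O[Si](C)(C)C(C)(C)C)cc1)[C@H]1[C@](O)(C(C)C)CC[C@]1(C)CC=O | intermediate
29 | (1R,3aR,5S,8S,8aS)-1,5-dihydroxy-3a,6-dimethyl-1-(propan-2-yl)-1,2,3,3a,4,5,8,8a-octahydroazulen-8-yl 4-[(tert-butyldimethylsilyl)oxy]benzoate | O[C@H]1C[C@@]2(C)CC[C@@](O)(C(C)C)[C@@H]2[C@@H](OC(=O)c2ccc(O[Si](C)(C)C(C)(C)C)cc2)C=C1C | intermediate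
30 | (1R,3aR,5S,8S,8aS)-5-(acetyloxy)-1-hydroxy-3a,6-dimethyl-1-(propan-2-yl)-1,2,3,3a,4,5,8,8a-octahydroazulen-8-yl 4-[(tert-butyldimethylsilyl)oxy]benzoate | CC(=O)O[C@H]1C[C@@]2(C)CC[C@@](O)(C(C)C)[C@@H]2[C@@H](OC(=O)c2ccc(O[Si](C)(C)C(C)(C)C)cc2)C=C1C | intermediate
31 | (1R,3aR,5S,8S,8aS)-5-(acetyloxy)-1-hydroxy-3a,6-dimethyl-1-(propan-2-yl)-1,2,3,3a,4,5,8,8a-octahydroazulen-8-yl 4-hydroxybenzoate | CC(=O)O[C@H]1C[C@@]2(C)CC[C@@](O)(C(C)C)[C@@H]2[C@@H](OC(=O)c2ccc(O)cc2)C=C1C | target

## Step count and risks

Total: 18 steps. Longest linear sequence: 17 steps (steps 1–12 and 14–18, from 1 and 2 to 31); step 13 is a one-step side branch.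

**Step 8 (key step).** The most likely failure is poor discrimination between the two faces of enolate 14 relative to C3, because methyl and the acetal arm differ only moderately in size. Premature protonation of the enolate is a secondary loss. The fallback puts the enolate face under auxiliary control; it sets out from 8 and returns at 16.
- Saponification of 8 (LiOH, aq THF/MeOH) gives (3R)-3-(2,2-dimethoxyethyl)-3,7-dimethyloct-6-enoic acid F1.
- Activation with pivaloyl chloride and acylation of lithiated (4S)-4-benzyl-1,3-oxazolidin-2-one gives imide F2.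
- Bromination of its boron enolate (Bu2BOTf, iPr2NEt, then N-bromosuccinimide) gives bromo imide F3.
- Hydroboration–oxidation gives alcohol F4 and Dess–Martin oxidation gives keto bromo imide F5.
- SmI2 closure then gives cyclised imide F6, with the benzyl group shielding one face of the chelated (Z)-enolate. The (4S)-auxiliary is chosen on the chelated-enolate model as the one matched with the substrate bias.
- LiBH4 removes the auxiliary reductively and gives diol 16.

**Step 1.** Enantioselection may be insufficient, since five-membered enones are harder substrates than six-membered ones for Grignard conjugate addition. The fallback forms the other C3–C bond; it sets out from 1 (as its Grignard reagent 3) and returns at 4. Reagent 3 is added to 3-ethoxycyclopent-2-en-1-one and the adduct is hydrolysed with dilute HCl (Stork–Danheiser transposition) to 3-(4-methylpent-3-en-1-yl)cyclopent-2-en-1-one F7. Copper-catalysed asymmetric conjugate addition of Al(CH3)3 (Cu(OTf)2, chiral NHC ligand, THF, −78 °C) then installs the methyl group.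

**Step 11.** Facial selectivity at C8 may erode if chelation by the C6 alkoxide is incomplete, and the magnesium aldolate may undergo retro-aldol. The fallback replaces substrate control by reagent control; it sets out from 19 (as the epimer mixture) and returns at 19. Oxidation (MnO2 or Dess–Martin periodinane) gives ynone F8. Noyori transfer hydrogenation with RuCl(p-cymene)[(R,R)-TsDPEN] in iPrOH, which by the usual sense of induction for alkynyl ketones should give the (R)-carbinol, returns to 19.

**Step 16.** The ring may close through the conformer with the chromium alkoxide axial, giving the wrong configuration at C1. The fallback corrects the centre by inversion; it sets out from 27 and returns at 30. The separated C1 epimer F9 is treated with acetic acid, PPh3 and diisopropyl azodicarboxylate (Mitsunobu reaction), which inverts C1 and gives acetate 30 directly.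

## Further compounds

F1 | step 8 | (3R)-3-(2,2-dimethoxyethyl)-3,7-dimethyloct-6-enoic acid | OC(=O)C[C@@](C)(CC(OC)OC)CCC=C(C)C
F2 | step 8 | (4S)-4-benzyl-3-[(3R)-3-(2,2-dimethoxyethyl)-3,7-dimethyloct-6-enoyl]-1,3-oxazolidin-2-one | O=C1OC[C@H](Cc2ccccc2)N1C(=O)C[C@@](C)(CC(OC)OC)CCC=C(C)C
F3 | step 8 | (4S)-4-benzyl-3-[(3R)-2-bromo-3-(2,2-dimethoxyethyl)-3,7-dimethyloct-6-enoyl]-1,3-oxazolidin-2-one (bromide epimers) | O=C1OC[C@H](Cc2ccccc2)N1C(=O)C(Br)[C@@](C)(CC(OC)OC)CCC=C(C)C
F4 | step 8 | (4S)-4-benzyl-3-[(3R)-2-bromo-3-(2,2-dimethoxyethyl)-6-hydroxy-3,7-dimethyloctanoyl]-1,3-oxazolidin-2-one (epimer mixture) | O=C1OC[C@H](Cc2ccccc2)N1C(=O)C(Br)[C@@](C)(CC(OC)OC)CCC(O)C(C)C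
F5 | step 8 | (4S)-4-benzyl-3-[(3R)-2-bromo-3-(2,2-dimethoxyethyl)-3,7-dimethyl-6-oxooctanoyl]-1,3-oxazolidin-2-one (bromide epimers) | O=C1OC[C@H](Cc2ccccc2)N1C(=O)C(Br)[C@@](C)(CC(OC)OC)CCC(=O)C(C)C
F6 | step 8 | (4S)-4-benzyl-3-{[(1R,2R,5R)-2-(2,2-dimethoxyethyl)-5-hydroxy-2-methyl-5-(propan-2-yl)cyclopentyl]carbonyl}-1,3-oxazolidin-2-one | O=C1OC[C@H](Cc2ccccc2)N1C(=O)[C@H]3[C@](O)(C(C)C)CC[C@]3(C)CC(OC)OC
F7 | step 1 | 3-(4-methylpent-3-en-1-yl)cyclopent-2-en-1-one | O=C1C=C(CCC=C(C)C)CC1
F8 | step 11 | 1-[(1R,2R,5R)-2-(2,2-dimethoxyethyl)-5-hydroxy-2-methyl-5-(propan-2-yl)cyclopentyl]but-2-yn-1-one | CC#CC(=O)[C@H]1[C@](O)(C(C)C)CC[C@]1(C)CC(OC)OC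
F9 | step 16 | (1R,3aR,5R,8S,8aS)-1,5-dihydroxy-3a,6-dimethyl-1-(propan-2-yl)-1,2,3,3a,4,5,8,8a-octahydroazulen-8-yl 4-[(tert-butyldimethylsilyl)oxy]benzoate | O[C@@H]1C[C@@]2(C)CC[C@@](O)(C(C)C)[C@@H]2[C@@H](OC(=O)c2ccc(O[Si](C)(C)C(C)(C)C)cc2)C=C1C
A1 | alternative 1 | 4,7-dimethoxy-6,8a-dimethyl-3-(propan-2-yl)-3-[(triethylsilyl)oxy]-2,3-dihydroazulen-1(8aH)-one (configured as in the SMILES) | COC1=C[C@@]2(C)C(=O)C[C@@](O[Si](CC)(CC)CC)(C(C)C)C2=C(OC)C=C1C
A2 | alternative 1 | (5R)-2-diazo-5-(2,5-dimethoxy-4-methylphenyl)-6-methyl-5-[(triethylsilyl)oxy]heptan-3-one | CC(=[N+]=[N-])C(=O)C[C@@](O[Si](CC)(CC)CC)(C(C)C)c1cc(OC)c(C)cc1OC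
A3 | alternative 2 | 8-[(tert-butyldimethylsilyl)oxy]-3a,6-dimethyloctahydroazulene-1,5-dione (trans-fused, configured as in the SMILES, one C6 epimer drawn) | O=C1C[C@@]2(C)CCC(=O)[C@@H]2[C@@H](O[Si](C)(C)C(C)(C)C)C[C@@H]1C
A4 | alternative 2 | 3-[(tert-butyldimethylsilyl)oxy]-5-methyl-2-(4-methylpent-4-enoyl)cyclopent-1-en-1-yl acetate (silyloxy carbon configured as in the SMILES) | CC(=O)OC1=C(C(=O)CCC(C)=C)[C@@H](O[Si](C)(C)C(C)(C)C)CC1C
A5 | alternative 3 | 3-{2-[(tert-butyldimethylsilyl)oxy]ethyl}-2-[(2Z)-1-hydroxy-3-iodobut-2-en-1-yl]-3-methylcyclopentan-1-one (configured as in the SMILES) | C/C(I)=C/[C@H](O)[C@H]1C(=O)CC[C@]1(C)CCO[Si](C)(C)C(C)(C)C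
A6 | alternative 3 | 3-{2-[(tert-butyldimethylsilyl)oxy]ethyl}cyclopent-2-en-1-one | O=C1C=C(CCO[Si](C)(C)C(C)(C)C)CC1
A7 | alternative 3 | (2Z)-3-iodobut-2-enal | C/C(I)=C/C=O
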